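**Plan**

Ring A is the central benzene: C1 bears the methide carbon C7, C2 a 4-hydroxyphenyl ring, C5 the CH2OH group and C6 the (4-hydroxyphenyl)ethynyl group.
Retrosynthesis: (i) the C7=C bond to the quinone ring goes back to a C7–OH carbinol with every OH silylated; (ii) C7–C1 and, in the same operation, C2–aryl are cut across a C1≡C2 aryne of ring A (diaryl ketone + aryl Grignard reagent + 1-bromo-2-chloroarene); (iii) C6–C(sp) (Sonogashira); (iv) C6–I back to C6–H of a 3-bromo-4-chlorobenzoate.
Enabling feature: C1 and C2 are neighbours that both carry carbon groups, so they can be the two ends of an aryne. The sp carbon on C6 flanks C1 and polarises the aryne, so the aryl nucleophile should enter at C2 and leave magnesium on C1. C7 is at ketone oxidation level with two equivalent para-oxygenated rings, so a symmetric benzophenone serves.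
Forward: no ring is built. The five rings are bought and joined in the order ring A + alkyne arm at C6, then C2–aryl and C1–C7 in one flask, then global desilylation with loss of water to the fuchsone.
Stereochemistry: none is needed. The target has no stereocentre, and the exocyclic C7=C bond is not stereogenic because the cyclohexadienone ring is symmetric.

Key step: step 7

Assumption: the two para-oxygenated rings on C7 are equivalent by proton shift in the target, so either may be drawn as the quinone ring; the compounds marked as starting materials are taken to be catalogue chemicals (TBS = tert-butyldimethylsilyl).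

**Route**

Step 1
Reactants: 1 methyl 3-bromo-4-chlorobenzoate
Product: 3 methyl 3-bromo-4-chloro-2-iodobenzoate, via arylmagnesium chloride 2 (not isolated)
Conditions: TMPMgCl·LiCl (1.2 eq), THF, −20 °C; then I2, −20 °C → rt; aq Na2S2O3
Reagents that add atoms: iodine, SMILES II
Why: The hindered magnesium amide should remove the most acidic ring proton, the one at C2 between the ester and the bromine (directed ortho-magnesiation, with the ester holding the base), and iodinolysis of the aryl–magnesium bond then gives the 2-iodide while the ortho-bromoarylmagnesium is cold enough not to lose magnesium halide.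

Step 2
Reactants: 3 methyl 3-bromo-4-chloro-2-iodobenzoate
Product: 4 (3-bromo-4-chloro-2-iodophenyl)methanol
Conditions: DIBAL-H (2.5 eq), CH2Cl2, −78 → 0 °C; aq Rochelle salt
Reagents that add atoms: none
Why: DIBAL-H reduction of an aryl ester should stop cleanly at the benzylic alcohol and not touch aryl iodide, bromide or chloride at low temperature.

Step 3
Reactants: 4 (3-bromo-4-chloro-2-iodophenyl)methanol
Product: 5 tert-butyl[(3-bromo-4-chloro-2-iodophenyl)methoxy]dimethylsilane
Conditions: TBSCl (1.2 eq), imidazole, DMF, rt
Reagents that add atoms: tert-butyldimethylsilyl chloride, SMILES CC(C)(C)[Si](C)(C)Cl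
Why: Standard silylation of a primary alcohol, needed so that no O–H proton quenches the organomagnesium species of step 7.

Step 4
Reactants: 5 tert-butyl[(3-bromo-4-chloro-2-iodophenyl)methoxy]dimethylsilane; 6 tert-butyl(4-ethynylphenoxy)dimethylsilane
Product: 7 tert-butyl{4-[(2-bromo-3-chloro-6-{[(tert-butyldimethylsilyl)oxy]methyl}phenyl)ethynyl]phenoxy}dimethylsilane
Conditions: PdCl2(PPh3)2 (3 mol %), CuI (5 mol %), Et3N–THF, degassed, rt → 40 °C
Reagents that add atoms: none
Why: Sonogashira coupling, in which oxidative addition at the C–I bond is far faster than at the C–Br and C–Cl bonds, so that only the iodide should be exchanged for the alkyne.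

Step 5
Reactants: 8 bis(4-hydroxyphenyl)methanone
Product: 9 bis{4-[(tert-butyldimethylsilyl)oxy]phenyl}methanone
Conditions: TBSCl (2.4 eq), imidazole, DMF, rt
Reagents that add atoms: tert-butyldimethylsilyl chloride, SMILES CC(C)(C)[Si](C)(C)Cl
Why: Standard silylation of both phenols, which removes the acidic protons and leaves the ketone as the only electrophilic site.

Step 6
Reactants: 10 (4-bromophenoxy)(tert-butyl)dimethylsilane
Product: 11 {4-[(tert-butyldimethylsilyl)oxy]phenyl}magnesium bromide (THF solution, titrated and used as such)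
Conditions: Mg turnings (activated), THF, 40 °C
Reagents that add atoms: magnesium, SMILES [Mg]
Why: Grignard formation by insertion of magnesium into the aryl–bromine bond, to which the aryl silyl ether is inert.

Step 7
Reactants: 7 tert-butyl{4-[(2-bromo-3-chloro-6-{[(tert-butyldimethylsilyl)oxy]methyl}phenyl)ethynyl]phenoxy}dimethylsilane; 11 {4-[(tert-butyldimethylsilyl)oxy]phenyl}magnesium bromide; 9 bis{4-[(tert-butyldimethylsilyl)oxy]phenyl}methanone
Product: 15 [4'-(TBSO)-4-(TBSOCH2)-3-{[4-(TBSO)phenyl]ethynyl}biphenyl-2-yl]bis[4-(TBSO)phenyl]methanol, via 2-chloroarylmagnesium chloride 12 (not isolated), via 3-alkynylaryne 13 (not isolated), via biarylmagnesium bromide 14 (not isolated)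
Conditions: i-PrMgCl·LiCl (1.1 eq), THF, 0 °C → rt; 11 (2 eq) added, then 60 °C; then 9 (3 eq), LaCl3·2LiCl (0.3 eq), 0 °C → rt; sat. aq NH4Cl, 0 °C
Reagents that add atoms: none
Why: Bromine–magnesium exchange at C1 of ring A gives a 2-chloroarylmagnesium species that loses MgCl2 on warming and forms the C1≡C2 aryne, the aryl Grignard reagent 11 adds across it (carbomagnesiation), and the aryl–magnesium bond left at C1 then adds to the carbonyl group of ketone 9, which makes the bond between C1 and the future methide carbon C7. The closest known reaction type is the aryne route to ortho-substituted biaryl Grignard reagents (arylmagnesiation of an aryne and capture by an electrophile, as used for m-terphenyls and biaryl phosphines), ended here by a Grignard addition to a diaryl ketone. No ring is closed and no stereocentre is formed, so there is no ring-closure mode or stereocontrol to secure. The step needs the aryl group at C2 and the magnesium at C1: the σ-withdrawing sp carbon of the alkynyl group on C6 polarises the aryne so that the nucleophile should attack the distal carbon C2 while negative charge builds up at C1 next to it, and attack at C1 would also be the more hindered one. Chemoselectivity rests on the order of addition, since the ketone meets the mixture only after the aryne has been consumed and is used in excess over all Grignard reagent present, and the lanthanum salt should favour addition over electron transfer at the crowded C1–Mg bond.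

Step 8
Reactants: 15 [4'-(TBSO)-4-(TBSOCH2)-3-{[4-(TBSO)phenyl]ethynyl}biphenyl-2-yl]bis[4-(TBSO)phenyl]methanol
Product: 17 selaginellin, via pentahydroxy carbinol 16 (not isolated)
Conditions: TBAF (6 eq), AcOH (6 eq), THF, 0 °C → rt; then aq citric acid (pH 4), EtOAc
Reagents that add atoms: none
Why: Fluoride buffered with acetic acid should cleave the four aryl and the one alkyl silyl ether without leaving a basic tertiary alkoxide next to the alkyne, and the freed bis(4-hydroxyphenyl) carbinol then loses water under mild acid to the quinone methide (fuchsone formation by dehydration), which is not stereogenic at the new double bond.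

**Compound list**

1 | methyl 3-bromo-4-chlorobenzoate | COC(=O)c1ccc(Cl)c(Br)c1 | starting material
2 | methyl 3-bromo-4-chloro-2-(chloromagnesio)benzoate | COC(=O)c1ccc(Cl)c(Br)c1[Mg]Cl | intermediate
3 | methyl 3-bromo-4-chloro-2-iodobenzoate | COC(=O)c1ccc(Cl)c(Br)c1I | intermediate
4 | (3-bromo-4-chloro-2-iodophenyl)methanol | OCc1ccc(Cl)c(Br)c1I | intermediate
5 | tert-butyl[(3-bromo-4-chloro-2-iodophenyl)methoxy]dimethylsilane | CC(C)(C)[Si](C)(C)OCc1ccc(Cl)c(Br)c1I | intermediate
6 | tert-butyl(4-ethynylphenoxy)dimethylsilane | C#Cc1ccc(O[Si](C)(C)C(C)(C)C)cc1 | starting material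
7 | tert-butyl{4-[(2-bromo-3-chloro-6-{[(tert-butyldimethylsilyl)oxy]methyl}phenyl)ethynyl]phenoxy}dimethylsilane | CC(C)(C)[Si](C)(C)OCc1ccc(Cl)c(Br)c1C#Cc1ccc(O[Si](C)(C)C(C)(C)C)cc1 | intermediate
8 | bis(4-hydroxyphenyl)methanone (4,4'-dihydroxybenzophenone) | O=C(c1ccc(O)cc1)c1ccc(O)cc1 | starting material
9 | bis{4-[(tert-butyldimethylsilyl)oxy]phenyl}methanone | O=C(c1ccc(O[Si](C)(C)C(C)(C)C)cc1)c1ccc(O[Si](C)(C)C(C)(C)C)cc1 | intermediate
10 | (4-bromophenoxy)(tert-butyl)dimethylsilane | CC(C)(C)[Si](C)(C)Oc1ccc(Br)cc1 | starting material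
11 | {4-[(tert-butyldimethylsilyl)oxy]phenyl}magnesium bromide | CC(C)(C)[Si](C)(C)Oc1ccc([Mg]Br)cc1 | intermediate
12 | (2-chloro-5-{[(tert-butyldimethylsilyl)oxy]methyl}-6-{[4-(tert-butyldimethylsilyloxy)phenyl]ethynyl}phenyl)magnesium chloride | CC(C)(C)[Si](C)(C)OCc1ccc(Cl)c([Mg]Cl)c1C#Cc1ccc(O[Si](C)(C)C(C)(C)C)cc1 | intermediate
13 | 3-{[4-(tert-butyldimethylsilyloxy)phenyl]ethynyl}-4-{[(tert-butyldimethylsilyl)oxy]methyl}benzyne (triple bond between ring carbons 1 and 2) | CC(C)(C)[Si](C)(C)OCC1=C(C#Cc2ccc(O[Si](C)(C)C(C)(C)C)cc2)C#CC=C1 | intermediate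
14 | [4'-(tert-butyldimethylsilyloxy)-4-{[(tert-butyldimethylsilyl)oxy]methyl}-3-{[4-(tert-butyldimethylsilyloxy)phenyl]ethynyl}biphenyl-2-yl]magnesium bromide | CC(C)(C)[Si](C)(C)OCc1ccc(-c2ccc(O[Si](C)(C)C(C)(C)C)cc2)c([Mg]Br)c1C#Cc1ccc(O[Si](C)(C)C(C)(C)C)cc1 | intermediate
15 | [4'-(tert-butyldimethylsilyloxy)-4-{[(tert-butyldimethylsilyl)oxy]methyl}-3-{[4-(tert-butyldimethylsilyloxy)phenyl]ethynyl}biphenyl-2-yl]bis[4-(tert-butyldimethylsilyloxy)phenyl]methanol | CC(C)(C)[Si](C)(C)OCc1ccc(-c2ccc(O[Si](C)(C)C(C)(C)C)cc2)c(C(O)(c2ccc(O[Si](C)(C)C(C)(C)C)cc2)c2ccc(O[Si](C)(C)C(C)(C)C)cc2)c1C#Cc1ccc(O[Si](C)(C)C(C)(C)C)cc1 | intermediate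
16 | {4'-hydroxy-4-(hydroxymethyl)-3-[(4-hydroxyphenyl)ethynyl]biphenyl-2-yl}bis(4-hydroxyphenyl)methanol | OCc1ccc(-c2ccc(O)cc2)c(C(O)(c2ccc(O)cc2)c2ccc(O)cc2)c1C#Cc1ccc(O)cc1 | intermediate
17 | selaginellin, 4-[{4'-hydroxy-4-(hydroxymethyl)-3-[(4-hydroxyphenyl)ethynyl]biphenyl-2-yl}(4-hydroxyphenyl)methylidene]cyclohexa-2,5-dien-1-one | O=C1C=CC(=C(c2ccc(O)cc2)c2c(-c3ccc(O)cc3)ccc(CO)c2C#Cc2ccc(O)cc2)C=C1 | target

**Count and risks**

Total step count: 8. Longest linear sequence: 6 steps (steps 1, 2, 3, 4, 7, 8).

Steps most likely to fail: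

Step 7. The aryl Grignard reagent may add to the aryne at C1 as well as at C2 (poor site selectivity), or the crowded biarylmagnesium may reduce the ketone by electron transfer instead of adding to it. The fallback uses known reactions only, sets out from 7 and comes back at 15. Bromine–lithium exchange on 7 with n-BuLi in THF at −78 °C should give the ortho-chloro aryllithium F1, which keeps its chloride at this temperature. Addition of ketone 9 at −78 °C and a cold aqueous quench should give the chloro carbinol F2. A Suzuki–Miyaura coupling of the aryl chloride in F2 with [4-(tert-butyldimethylsilyloxy)phenyl]boronic acid (Pd2(dba)3, SPhos, anhydrous K3PO4, toluene, 90 °C) should then give 15. In this order the C1–C7 bond is made first by an ordinary aryllithium addition and the C2–aryl bond afterwards by cross-coupling, so the positions are fixed by the two halogens and not by the polarisation of an aryne.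

Step 8. The tertiary carbinol oxygen may attack the neighbouring alkyne (5-exo- or 6-endo-dig hydroalkoxylation) while fluoride keeps the medium basic, before water is lost; cleavage of the alkyl silyl ether may also lag behind. The fallback sets out from 15 and comes back at 17, and removes the carbinol oxygen before the last silyl group. KHF2 in MeOH–THF at rt should cleave only the four aryl silyl ethers under weakly acidic conditions. The tetraphenol carbinol F3 so formed should lose water in the flask or on mildly acidic work-up to the fuchsone silyl ether F4, in which no nucleophilic oxygen is left next to the alkyne. The primary silyl ether of F4 is then taken off with AcOH–THF–H2O (3:1:1) at 40 °C to give 17.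

Step 1. The base may deprotonate the other position ortho to the ester (C6), or the metalated arene may add to the ester of a second molecule. The fallback sets out from 1 and comes back at 4, and moves the site-determining metalation to the free acid, which has no electrophilic carbonyl group. Saponification of 1 (LiOH, THF–H2O, then HCl) gives 3-bromo-4-chlorobenzoic acid F5. Carboxylate-directed lithiation with LiTMP (2.2 eq, THF, −78 °C) should give the dilithio species F6, metalated at the C–H flanked by the carboxylate and the bromine. Quenching with I2 should give 3-bromo-4-chloro-2-iodobenzoic acid F7, and reduction with BH3·THF (0 °C → rt) gives 4.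

Further compounds
F1 | step 7 | (2-chloro-5-{[(tert-butyldimethylsilyl)oxy]methyl}-6-{[4-(tert-butyldimethylsilyloxy)phenyl]ethynyl}phenyl)lithium | CC(C)(C)[Si](C)(C)OCc1ccc(Cl)c([Li])c1C#Cc1ccc(O[Si](C)(C)C(C)(C)C)cc1
F2 | step 7 | (6-chloro-3-{[(tert-butyldimethylsilyl)oxy]methyl}-2-{[4-(tert-butyldimethylsilyloxy)phenyl]ethynyl}phenyl)bis[4-(tert-butyldimethylsilyloxy)phenyl]methanol | CC(C)(C)[Si](C)(C)OCc1ccc(Cl)c(C(O)(c2ccc(O[Si](C)(C)C(C)(C)C)cc2)c2ccc(O[Si](C)(C)C(C)(C)C)cc2)c1C#Cc1ccc(O[Si](C)(C)C(C)(C)C)cc1
F3 | step 8 | [4'-hydroxy-4-{[(tert-butyldimethylsilyl)oxy]methyl}-3-[(4-hydroxyphenyl)ethynyl]biphenyl-2-yl]bis(4-hydroxyphenyl)methanol | OC(c1ccc(O)cc1)(c1ccc(O)cc1)c1c(-c2ccc(O)cc2)ccc(CO[Si](C)(C)C(C)(C)C)c1C#Cc1ccc(O)cc1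
F4 | step 8 | selaginellin tert-butyldimethylsilyl ether at the CH2OH group | O=C1C=CC(=C(c2ccc(O)cc2)c2c(-c3ccc(O)cc3)ccc(CO[Si](C)(C)C(C)(C)C)c2C#Cc2ccc(O)cc2)C=C1
F5 | step 1 | 3-bromo-4-chlorobenzoic acid | OC(=O)c1ccc(Cl)c(Br)c1
F6 | step 1 | lithium 3-bromo-4-chloro-2-lithiobenzoate | [Li]OC(=O)c1ccc(Cl)c(Br)c1[Li]
F7 | step 1 | 3-bromo-4-chloro-2-iodobenzoic acid | OC(=O)c1ccc(Cl)c(Br)c1I
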